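Readings and results are simulated with made-up constants, noise included.

At the first reading, 3.00 min, the elm flask shows D at 0.4%; at the last, 40.0 min, D reads 0%. Elm is the flask we are asked about.

all flasks: D 22 mM

| flask | Z | X | remark | time |
|---|---|---|---|---|
| elm | 44 mM | 1.1 mM | the very flask that is asked about, followed so far |  |
| alder | 44 mM | 0.74 mM | run made earlier |  |
| flask | 44.0 mM | 1.1 mM |  | 1.5 h |

- elm (time / min: L / %, J / %, D / %): 3.00: 15.3, 84.5, 0.4; 5.00: 14.1, 84.3, 0.6; 10.0: 15.4, 85.2, 0; 20.0: 15.0, 85.3, 0.4; 40.0: 14.0, 84.5, 0
- alder (time / min: L / %, J / %, D / %): 3.00: 10.3, 87.4, 1.5; 5.00: 10.4, 89.4, 0.4; 10.0: 10.5, 89.4, 0.3; 20.0: 11.5, 89.3, 0; 40.0: 11.1, 88.7, 0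

(scatter of a reading: 0.5 percentage points)

- percent here means D units held: one J counts as two
- the reaction counts as stopped when no species that holds the D changes by six tenths of a point or more over the second half of the time

* why nothing more happens at 1.5 h, or that something still does (it is still moving / all of D has reacted / no working catalyst is left / forward and back rates have come level)
* how much L there is at 1.5 h, in percent of the D charged
* how much J there is at 1.5 h, in percent of the D charged
* amount of L if the flask were left three thousand times as long, in percent of the D charged

We keep the books on the D charged, using the mean of the elm readings: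

D left: 0.280%
In L: 14.8%
In J, two D units each: 84.8%
Total: 99.9%

The elm books close, and we read no trend above the scatter of 0.5 percentage points. The alder flask, with less X, holds less L: 10.8%. So we divide the L entry, in mM, by the X charged:

Elm: 2.95
Alder: 3.20
Mean: 3.08

That mean is our carried quantity, the L left per X charged, read with D and Z at these charges. For the flask at 1.5 h we reckon:

[L] / [D] charged = 15.4%
J = 84.6%

With D reading 0%, we expect these entries to stand.

The forecast gives all of D has reacted, L 14.8%, J 85% and long-term L 14.8%, calling the plateau “a kinetic product split fixed while D was being consumed”.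

The flask gives all of D has reacted, L 15.2%, J 84.8% and long-term L 15.2%.

    Q → X + E (k = 7.00 s⁻¹)
    G → X + L (k = 1.30 s⁻¹)
    Z + X ⇌ Q (K = 12.0 L mol⁻¹, k = 3000 L mol⁻¹ s⁻¹)
    D + X ⇌ G (K = 24.0 L mol⁻¹, k = 58.0 L mol⁻¹ s⁻¹)
    D + L → J (k = 5.90 L mol⁻¹ s⁻¹)

That is 3.05 L per X charged, with 0% of D left. In this flask the turning of D + L into J turns over 42.4% of the D charged, and each turn takes one D and one L, which makes 84.8% in D units. Part of that J entry is owed to the way back from G to D + X: in the run with that way back struck out, J stands at 70.0% against 84.8%.

For a neighbour flask with 0.66 mM of X, its D and Z charged as here, the carried quantity gives L at 9.23%. That neighbour flask gives 9.60%.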